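Assumption: 3-bromo-4,5-dihydroxybenzaldehyde (4) is taken as a catalogue compound; C1–C6 and C7 denote ring A and its methylene carbon, C1'–C6' and C7' those of ring B.

## Structural features

The target 13 is an unsymmetrical dibenzyl ether: two benzene rings joined through the chain C1–C7–O–C7'–C1', with no stereocentre. Ring A carries bromine on C2 and C6, hydroxyl on C3 and C4 and its only hydrogen on C5; ring B is hexasubstituted, with bromine on C2', C5' and C6' and hydroxyl on C3' and C4'. The fragile groups are the two catechols, which air in basic medium or any source of positive bromine turns into ortho-quinones, and the benzylic ether, which lies para to O4 and O4' so that either free para-hydroxyl can expel the other half as a quinone methide, and which HBr or strong Lewis acids cleave outright. Five aryl–bromine bonds rule out hydrogenolysis, organolithium reagents and dissolving metals late in the route. The skeleton is simple; the difficulty is to place five bromines on two rings that differ by one halogen, to keep C5 of ring A unsubstituted, and to keep the ether unsymmetrical and intact. The key step exploits the fact that C2 and C6 of ring A and C2' and C6' of ring B are the carbons ortho and para to O3 and O3', whereas C5 is meta to O3 and neighbours only O4. With O3–H and O3'–H free and O4 and O4' tied up as electron-poor esters, one directing rule serves both rings, and the fifth bromine on C5' comes with the starting material; the key-step pair 11 (one bromine) and 12 (five bromines) maps atom for atom onto 13. The weak point is the hydroxy-ester motif (free O3–H beside an O4 ester), which can shift its acyl group to O3 through the phenoxide, so the motif is trapped by silylation as soon as it forms and is later released and brominated without base.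

## Logic of the disconnections

13 ⇒ 12. The two ester bonds O4–C(=O) and O4'–C(=O) are cut. The free catechols would not survive positive bromine, so they are uncovered only in the last step. The gain is that 12 already carries every bromine and needs nothing but solvolysis. The forward step must cleave two hindered aryl esters without oxidising the catecholates or solvolysing the ether: oxygen-free, cold, short, with an acidic quench.

12 ⇒ 11. The four bonds C2–Br, C6–Br, C2'–Br and C6'–Br are cut, because these are exactly the carbons ortho and para to the free O3 and O3' hydroxyls. This removes four of the five halogens in one operation and leaves two rings that differ only by the bromine on C5'. The forward step must substitute only these four sites, reach completion at the crowded positions of ring B, stay ionic (no radical attack at C7 or C7'), and find the acyl groups still on O4 and O4'.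

11 ⇒ 10. The two bonds O3–Si and O3'–Si are cut. The hydroxyls that direct the bromination must be masked while the ether is made, since they would be alkylated in place of the alcohol. The forward unmasking must not pass through a phenoxide beside the ester, which calls for an acidic fluoride source.

10 ⇒ 9 + 8. The bond C7–O is cut, which divides the molecule into two halves of nearly equal size and makes the route convergent. Ring A is taken as the electrophile (9) because it lacks the electron-withdrawing bromine and ionises more readily; ring B supplies the alcohol (8). The forward step must form a benzylic ether without alkoxide, which would attack the aryl esters; a silver-assisted, base-free alkylation answers this.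

9 ⇒ 7 ⇒ 3, and 8 ⇒ 6. These are changes of oxidation level at C7 and C7' (C–Br to C–OH to C=O); no skeletal bond is cut. The aldehyde level is needed at the start because only the formyl group distinguishes O4 from O3. The forward steps must reduce an aldehyde and activate an alcohol in the presence of an aryl ester and an aryl silyl ether.

3 ⇒ 1 (through 2), and 6 ⇒ 4 (through 5). The bonds O3–Si and O4–acyl are cut. The para formyl group makes O4–H the more acidic hydroxyl, so one equivalent of base and one of acylating agent should functionalise O4, and silylation in the same flask fixes the result before the acyl group can move. The gain is that each half comes from a catechol aldehyde in one operation. The demand is regiocontrol; it is most severe for 4, whose O4 is also the more hindered oxygen.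

## Other disconnections considered

Alternative 1: The cut removes C1'–C2' and C5'–C6', so ring B is built and not substituted.
- Forward step: 2,5-dibromo-3,4-bis(methoxymethoxy)thiophene 1,1-dioxide A2 would serve as the diene and 3-bromoprop-2-yn-1-yl 2,6-dibromo-3,4-bis(methoxymethoxy)benzyl ether A3 as the dienophile. Thermal Diels–Alder addition and cheletropic extrusion of the sulfonyl bridge would give A1, the tetrakis(methoxymethyl) ether of 13.
- In its favour: every substituent of the hexasubstituted ring B is carried in by a component, A2 is symmetrical so no orientation problem exists, and no electrophilic substitution has to be forced into a crowded position. On this point it is better than the chosen plan, whose hardest event is the last bromination of ring B.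
- Against it here: A2 requires S-oxidation of an electron-rich dialkoxythiophene, which competes with ring oxidation and gives dioxides prone to dimerise. A3 is an unactivated haloalkyne, so the cycloaddition is poorly matched and would need high temperature. Ring A inside A3 still needs its 2,6-dibromo pattern, most plausibly by the same hydroxyl-directed bromination, so the chosen logic is only halved, not avoided. The four acetal groups of A1 must be removed with acid in a protic medium, the conditions under which the para-hydroxybenzyl ether ionises.
- Comparison: structurally it is more secure for ring B and equal for ring A. Mechanistically it trades a well-understood aromatic substitution for a cycloaddition of uncertain rate. The final deprotection is equally delicate in both plans (acid for A1, base for 12). In step count it is longer, since A2 and A3 each need several steps before the union.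

Alternative 2: The cut removes C2–C3 and C4–C5 of ring A.
- Forward step: the pyrone 3,5-dibromo-4-{[(2,5,6-tribromo-3,4-diacetoxybenzyl)oxy]methyl}-2H-pyran-2-one A5 would add across its C3 and C6 to bis(pinacolatoboryl)acetylene A6. The bridged lactone would lose its carboxyl bridge in a retro-Diels–Alder step and aromatise to 2,6-dibromo-3,4-bis(pinacolboryl)benzyl 2,5,6-tribromo-3,4-diacetoxybenzyl ether A4, in which ring A bears pinacolboryl groups on C3 and C4. Oxidation of both C–B bonds of A4 and removal of the acetates would follow.
- In its favour: 3,5-dibromo-2-pyrones are established ambiphilic dienes, and pyrone–alkynylboronate cycloaddition with decarboxylation is a known entry to arylboronates. C5–H is inherited from pyrone C6–H, so over-bromination at C5 cannot occur at all; on this point it is better than the chosen plan, which relies on stoichiometry and on the acyl group on O4. Both oxygens are placed unambiguously.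
- Against it here: A5 already contains the complete ring B, whose three bromines must still come from the kind of bromination used in the chosen plan, so nothing is saved there. A 4-alkoxymethyl-3,5-dibromopyrone is not simple to prepare. The cycloaddition of A6 needs prolonged heating, which the aryl acetates and the benzylic ether must survive. Oxidative cleavage of the two neighbouring C–B bonds of A4 liberates a catechol in the presence of oxidant and base, where it is most easily destroyed, and boron groups flanked by bromine are liable to protodeboronation.
- Comparison: equal in convergence and in the mild ester cleavage at the end; better in the certainty of the C5–H position; worse in mechanistic risk (thermal cycloaddition plus double oxidation against one aromatic substitution) and clearly worse in step count.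

Alternative 3: The cut removes C1–C7 and C1'–C7', so both methylene carbons and the ether oxygen come from one reagent, bis(chloromethyl) ether A10.
- Forward step: 3,5-dibromo-1,2-bis(tert-butyldimethylsilyloxy)benzene A8 would be deprotonated between its two bromines with TMPMgCl·LiCl and the arylmagnesium of A8 added to an excess of A10. After removal of the excess, the arylmagnesium from 3,4,6-tribromo-1,2-bis(tert-butyldimethylsilyloxy)benzene A9, formed at its only C–H, would be added to give A7, the tetrakis(tert-butyldimethylsilyl) ether of 13.
- In its favour: it is the shortest and most convergent assembly conceivable, with every bromine in place before the coupling and no late halogenation. In step economy and in freedom from late regiochemical questions it is better than the chosen plan.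
- Against it here: A10 is a volatile, potent human carcinogen, and the plan requires its use in excess and its evaporation. The outcome depends on statistical control of mono- against double addition. The arylmagnesium species from A8 and A9, each flanked by two ortho bromines, can eliminate to arynes or let halogens migrate. A9 has a substitution pattern that direct bromination of a catechol does not deliver, so its preparation is a problem of its own. Fluoride removal of the four silyl groups of A7 produces para-phenoxides on both sides of the benzylic ether.
- Comparison: structurally equal (the same ether, no stereochemistry), equal in the fragility of the last deprotection, and better in step count. It is mechanistically far less secure and not acceptable on safety grounds, whereas every step of the chosen plan is a standard operation.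

Key step: step 8

## Route

Step 1
Reactants: 1 3,4-dihydroxybenzaldehyde
Product: 3 3-(tert-butyldimethylsilyloxy)-4-(pivaloyloxy)benzaldehyde, via 3-hydroxy-4-(pivaloyloxy)benzaldehyde 2 (not isolated)
Conditions: Et3N (1.0 equiv), PivCl (1.0 equiv), THF, −20 °C; then imidazole, TBSCl, DMF, 0 °C to rt (same flask)
Reagents that add atoms: pivaloyl chloride CC(C)(C)C(Cl)=O; tert-butyldimethylsilyl chloride CC(C)(C)[Si](C)(C)Cl
Why: Regioselective acylation of a catechol monophenoxide followed by silylation: the 4-OH is the more acidic hydroxyl because its anion is conjugated with the para formyl group, so one equivalent of Et3N generates the O4 phenoxide, which takes the pivaloyl group; silylating the remaining 3-OH at once freezes this regiochemistry before the hindered acyl group can shift to O3.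

Step 2
Reactants: 4 3-bromo-4,5-dihydroxybenzaldehyde
Product: 6 3-bromo-5-(tert-butyldimethylsilyloxy)-4-(pivaloyloxy)benzaldehyde, via 3-bromo-5-hydroxy-4-(pivaloyloxy)benzaldehyde 5 (not isolated)
Conditions: Et3N (1.0 equiv), PivCl (1.0 equiv), THF, −20 to 0 °C; then imidazole, TBSCl, DMF, 0 °C to rt (same flask)
Reagents that add atoms: pivaloyl chloride CC(C)(C)C(Cl)=O; tert-butyldimethylsilyl chloride CC(C)(C)[Si](C)(C)Cl
Why: The same monophenoxide acylation and in-flask silylation; the ortho bromine widens the acidity gap in favour of the hydroxyl para to the formyl group, although that oxygen is also the more hindered one, which is why this step is counted among the uncertain ones.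

Step 3
Reactants: 3 3-(tert-butyldimethylsilyloxy)-4-(pivaloyloxy)benzaldehyde
Product: 7 3-(tert-butyldimethylsilyloxy)-4-(pivaloyloxy)benzyl alcohol
Conditions: NaBH4, THF/MeOH (9:1), −10 °C; aqueous NH4Cl
Reagents that add atoms: none
Why: Chemoselective hydride reduction of an aromatic aldehyde; at low temperature and with little methanol the aryl pivalate and the aryl silyl ether are not attacked.

Step 4
Reactants: 6 3-bromo-5-(tert-butyldimethylsilyloxy)-4-(pivaloyloxy)benzaldehyde
Product: 8 3-bromo-5-(tert-butyldimethylsilyloxy)-4-(pivaloyloxy)benzyl alcohol
Conditions: NaBH4, THF/MeOH (9:1), −10 °C; aqueous NH4Cl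
Reagents that add atoms: none
Why: The same chemoselective aldehyde reduction; the aryl bromide is inert to NaBH4 and the ester and silyl ether survive the short, cold reaction.

Step 5
Reactants: 7 3-(tert-butyldimethylsilyloxy)-4-(pivaloyloxy)benzyl alcohol
Product: 9 3-(tert-butyldimethylsilyloxy)-4-(pivaloyloxy)benzyl bromide
Conditions: CBr4, PPh3, CH2Cl2, 0 °C
Reagents that add atoms: carbon tetrabromide BrC(Br)(Br)Br
Why: Appel reaction: neutral conversion of a primary benzylic alcohol into the bromide through the alkoxyphosphonium ion, with no acid that could remove the silyl group; the para acyloxy group (no free para-hydroxyl) keeps the bromide from ionising to a quinone methide.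

Step 6
Reactants: 9 3-(tert-butyldimethylsilyloxy)-4-(pivaloyloxy)benzyl bromide; 8 3-bromo-5-(tert-butyldimethylsilyloxy)-4-(pivaloyloxy)benzyl alcohol
Product: 10 3-(tert-butyldimethylsilyloxy)-4-(pivaloyloxy)benzyl 3-bromo-5-(tert-butyldimethylsilyloxy)-4-(pivaloyloxy)benzyl ether
Conditions: Ag2O (1.5 equiv), 4 Å molecular sieves, CH2Cl2, rt, dark
Reagents that add atoms: none
Why: Ag2O-promoted Williamson-type etherification: silver assists the departure of bromide from the benzylic carbon and the oxide takes up the proton, so no alkoxide is present that could transesterify the aryl pivalates; 9 is the electrophile because its ring lacks the electron-withdrawing bromine.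

Step 7
Reactants: 10 3-(tert-butyldimethylsilyloxy)-4-(pivaloyloxy)benzyl 3-bromo-5-(tert-butyldimethylsilyloxy)-4-(pivaloyloxy)benzyl ether
Product: 11 3-hydroxy-4-(pivaloyloxy)benzyl 3-bromo-5-hydroxy-4-(pivaloyloxy)benzyl ether
Conditions: HF·pyridine, pyridine/THF, 0 °C to rt
Reagents that add atoms: none
Why: Fluoride cleavage of aryl silyl ethers driven by the Si–F bond; under acidic HF·pyridine the phenols are released as neutral OH groups and not as phenoxides, which an O4-to-O3 acyl shift would need, and pivalates are stable to this reagent.

Step 8
Reactants: 11 3-hydroxy-4-(pivaloyloxy)benzyl 3-bromo-5-hydroxy-4-(pivaloyloxy)benzyl ether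
Product: 12 2,6-dibromo-3-hydroxy-4-(pivaloyloxy)benzyl 2,5,6-tribromo-3-hydroxy-4-(pivaloyloxy)benzyl ether
Conditions: NBS (4.1 equiv), MeCN, 0 °C to rt (40 °C at the end if needed), dark; aqueous Na2S2O3
Reagents that add atoms: N-bromosuccinimide O=C1CCC(=O)N1Br
Why: Electrophilic aromatic substitution: polarised NBS in MeCN transfers positive bromine to the ring, the arenium ion is stabilised by the lone pair of the free O3 (O3') hydroxyl, and loss of the proton to the succinimide anion restores aromaticity, four times in all. The closest known reaction type is the NBS ortho/para bromination of phenols, in particular the double bromination of 3-hydroxy-4-alkoxybenzaldehydes at the carbons next to and across from the hydroxyl. No ring closes and no stereocentre forms. The step needs site selectivity: only C6 and C6' (para) and C2 and C2' (ortho) receive the strong donation of a free OH, C5 of ring A is meta to O3 and sees only the feeble donation of the acylated O4, the ipso carbons C1 and C1' are meta to the free hydroxyl, and the second ortho site of each hydroxyl (C4, C4') is occupied. Ring B has no free position left once C2' and C6' are filled, because C5' already carries its bromine, so two equivalents are consumed per ring and the small excess finds no activated site. The step also needs chemoselectivity for the ring over the benzylic C7–H and C7'–H bonds, which darkness, a polar solvent and low temperature should secure by suppressing the radical chain, and the esters on O4 and O4' prevent oxidation to ortho-quinones. NBS delivers succinimide and not HBr, so the benzylic ether is not cleaved, and no base is present that could shift a pivaloyl group before the ring is brominated. The last substitution on ring B creates a hexasubstituted ring and is the slowest, so gentle warming at the end may be required.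

Step 9
Reactants: 12 2,6-dibromo-3-hydroxy-4-(pivaloyloxy)benzyl 2,5,6-tribromo-3-hydroxy-4-(pivaloyloxy)benzyl ether
Product: 13 2,6-dibromo-3,4-dihydroxybenzyl 2,5,6-tribromo-3,4-dihydroxybenzyl ether (CNP0152798.0)
Conditions: K2CO3 (3 equiv), degassed MeOH, Ar, 0 °C to rt; then 1 M HCl, 0 °C
Reagents that add atoms: none
Why: Base-mediated methanolysis of aryl esters: methoxide attacks the pivaloyl carbonyl and the electron-poor bromophenoxides are good leaving groups; exclusion of oxygen protects the catecholates from oxidation, and the cold acidic quench returns the neutral catechols before the ether can solvolyse.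

## Compound list

1 | 3,4-dihydroxybenzaldehyde | O=Cc1ccc(O)c(O)c1 | starting material
2 | 3-hydroxy-4-(pivaloyloxy)benzaldehyde (formed in the flask, not isolated) | CC(C)(C)C(=O)Oc1ccc(C=O)cc1O | intermediate
3 | 3-(tert-butyldimethylsilyloxy)-4-(pivaloyloxy)benzaldehyde | CC(C)(C)C(=O)Oc1ccc(C=O)cc1O[Si](C)(C)C(C)(C)C | intermediate
4 | 3-bromo-4,5-dihydroxybenzaldehyde | O=Cc1cc(O)c(O)c(Br)c1 | starting material
5 | 3-bromo-5-hydroxy-4-(pivaloyloxy)benzaldehyde (formed in the flask, not isolated) | CC(C)(C)C(=O)Oc1c(O)cc(C=O)cc1Br | intermediate
6 | 3-bromo-5-(tert-butyldimethylsilyloxy)-4-(pivaloyloxy)benzaldehyde | CC(C)(C)C(=O)Oc1c(O[Si](C)(C)C(C)(C)C)cc(C=O)cc1Br | intermediate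
7 | 3-(tert-butyldimethylsilyloxy)-4-(pivaloyloxy)benzyl alcohol | CC(C)(C)C(=O)Oc1ccc(CO)cc1O[Si](C)(C)C(C)(C)C | intermediate
8 | 3-bromo-5-(tert-butyldimethylsilyloxy)-4-(pivaloyloxy)benzyl alcohol | CC(C)(C)C(=O)Oc1c(O[Si](C)(C)C(C)(C)C)cc(CO)cc1Br | intermediate
9 | 3-(tert-butyldimethylsilyloxy)-4-(pivaloyloxy)benzyl bromide | CC(C)(C)C(=O)Oc1ccc(CBr)cc1O[Si](C)(C)C(C)(C)C | intermediate
10 | 3-(tert-butyldimethylsilyloxy)-4-(pivaloyloxy)benzyl 3-bromo-5-(tert-butyldimethylsilyloxy)-4-(pivaloyloxy)benzyl ether | CC(C)(C)C(=O)Oc1ccc(COCc2cc(O[Si](C)(C)C(C)(C)C)c(OC(=O)C(C)(C)C)c(Br)c2)cc1O[Si](C)(C)C(C)(C)C | intermediate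
11 | 3-hydroxy-4-(pivaloyloxy)benzyl 3-bromo-5-hydroxy-4-(pivaloyloxy)benzyl ether | CC(C)(C)C(=O)Oc1ccc(COCc2cc(O)c(OC(=O)C(C)(C)C)c(Br)c2)cc1O | intermediate
12 | 2,6-dibromo-3-hydroxy-4-(pivaloyloxy)benzyl 2,5,6-tribromo-3-hydroxy-4-(pivaloyloxy)benzyl ether | CC(C)(C)C(=O)Oc1cc(Br)c(COCc2c(Br)c(O)c(OC(=O)C(C)(C)C)c(Br)c2Br)c(Br)c1O | intermediate
13 | 2,6-dibromo-3,4-dihydroxybenzyl 2,5,6-tribromo-3,4-dihydroxybenzyl ether (CNP0152798.0) | Oc1cc(Br)c(COCc2c(Br)c(O)c(O)c(Br)c2Br)c(Br)c1O | target

## Step count and least certain steps

Total: 9 steps. Longest linear sequence: 7 steps (steps 1, 3, 5, 6, 7, 8, 9 from 1); the branch from 4 has 6 steps (2, 4, 6, 7, 8, 9).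

**Step 8 (key step).**
- What may go wrong: incomplete substitution at the crowded C2' and C6' of ring B, leaving under-brominated material that is hard to separate. Radical hydrogen abstraction at C7 or C7' would lead to oxidative cleavage of the ether. An acyl shift before bromination would redirect substitution towards C5 and the ipso carbon.
- Fallback (sets out from 5 and 9, returns at 12): ring B is finished before the ether exists. Step 2 is stopped after the acylation and 5 is isolated. Two equivalents of NBS in MeCN, with a trace of acid and warming if needed, brominate the carbons ortho and para to its free hydroxyl to give 2,5,6-tribromo-3-hydroxy-4-(pivaloyloxy)benzaldehyde F1; forcing conditions are harmless on the way to F1 because no benzylic ether is present. TBSOTf and 2,6-lutidine silylate the hindered phenol of F1 to 2,5,6-tribromo-3-(tert-butyldimethylsilyloxy)-4-(pivaloyloxy)benzaldehyde F2. NaBH4 reduces F2 to 2,5,6-tribromo-3-(tert-butyldimethylsilyloxy)-4-(pivaloyloxy)benzyl alcohol F3. Ag2O joins F3 with 9 as in step 6 to give 3-(tert-butyldimethylsilyloxy)-4-(pivaloyloxy)benzyl 2,5,6-tribromo-3-(tert-butyldimethylsilyloxy)-4-(pivaloyloxy)benzyl ether F4. HF·pyridine removes both silyl groups of F4 to give 3-hydroxy-4-(pivaloyloxy)benzyl 2,5,6-tribromo-3-hydroxy-4-(pivaloyloxy)benzyl ether F5, whose ring B is already complete. Two equivalents of NBS then brominate F5 only at C6 and C2 of ring A, the two least hindered of the four substitutions, to give 12.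

**Step 2.**
- What may go wrong: poor regioselectivity of the acylation, since the oxygen that should react lies between bromine and the second hydroxyl while the other is unhindered. A shift of the pivaloyl group to the neighbouring oxygen before silylation would give the regioisomeric silyl ester, which would be carried forward unnoticed. Step 1 shares this risk to a smaller degree.
- Fallback (sets out from commercial 5-bromovanillin F6 in place of 4, returns at 5): the regiochemistry is bought and not made. PivCl, Et3N and catalytic DMAP acylate the only hydroxyl of F6 to give 2-bromo-4-formyl-6-methoxyphenyl pivalate F7. BBr3 in CH2Cl2 at −78 °C cleaves the methyl ether of F7, ester and aldehyde being tolerated at this temperature, to give 5, which is silylated as in the second stage of step 2 to reach 6.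

**Step 6.**
- What may go wrong: slow heterogeneous alkylation, which would allow hydrolysis of 9 by the water that the reaction forms, formation of symmetrical ethers, or loss of a silyl group followed by alkylation of the phenol.
- Fallback (sets out from 7 and 8, returns at 10, and replaces steps 5 and 6): 7 with Cl3CCN and catalytic DBU in CH2Cl2 gives 3-(tert-butyldimethylsilyloxy)-4-(pivaloyloxy)benzyl 2,2,2-trichloroacetimidate F8. Catalytic TMSOTf in CH2Cl2 at −20 °C activates F8 towards 8 and gives 10 with loss of trichloroacetamide, an acid-catalysed benzylation in place of the silver-assisted alkylation.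

**Step 9.**
- What may go wrong: oxidation of the catecholates by traces of air, exchange of the benzylic ether with methanol through a quinone methide, or sluggish cleavage of the ring B ester that sits between bromine and hydroxyl.
- Fallback (sets out from 12, returns at 13): excess i-Bu2AlH in CH2Cl2 at −78 °C cleaves both pivalates reductively in an aprotic medium, giving 2,2-dimethylpropan-1-ol and leaving the phenols bound to aluminium until a cold quench with aqueous tartaric acid liberates 13. Hydride reduction replaces solvolysis, so neither methoxide nor a protic nucleophile is present. No new compound arises on this path, hence the entry F0.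

## Further compounds

F1 | step 8 | 2,5,6-tribromo-3-hydroxy-4-(pivaloyloxy)benzaldehyde | CC(C)(C)C(=O)Oc1c(O)c(Br)c(C=O)c(Br)c1Br
F2 | step 8 | 2,5,6-tribromo-3-(tert-butyldimethylsilyloxy)-4-(pivaloyloxy)benzaldehyde | CC(C)(C)C(=O)Oc1c(O[Si](C)(C)C(C)(C)C)c(Br)c(C=O)c(Br)c1Br
F3 | step 8 | 2,5,6-tribromo-3-(tert-butyldimethylsilyloxy)-4-(pivaloyloxy)benzyl alcohol | CC(C)(C)C(=O)Oc1c(O[Si](C)(C)C(C)(C)C)c(Br)c(CO)c(Br)c1Br
F4 | step 8 | 3-(tert-butyldimethylsilyloxy)-4-(pivaloyloxy)benzyl 2,5,6-tribromo-3-(tert-butyldimethylsilyloxy)-4-(pivaloyloxy)benzyl ether | CC(C)(C)C(=O)Oc1ccc(COCc2c(Br)c(O[Si](C)(C)C(C)(C)C)c(OC(=O)C(C)(C)C)c(Br)c2Br)cc1O[Si](C)(C)C(C)(C)C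
F5 | step 8 | 3-hydroxy-4-(pivaloyloxy)benzyl 2,5,6-tribromo-3-hydroxy-4-(pivaloyloxy)benzyl ether | CC(C)(C)C(=O)Oc1ccc(COCc2c(Br)c(O)c(OC(=O)C(C)(C)C)c(Br)c2Br)cc1O
F6 | step 2 | 5-bromovanillin | COc1cc(C=O)cc(Br)c1O
F7 | step 2 | 2-bromo-4-formyl-6-methoxyphenyl pivalate | COc1cc(C=O)cc(Br)c1OC(=O)C(C)(C)C
F8 | step 6 | 3-(tert-butyldimethylsilyloxy)-4-(pivaloyloxy)benzyl 2,2,2-trichloroacetimidate | CC(C)(C)C(=O)Oc1ccc(COC(=N)C(Cl)(Cl)Cl)cc1O[Si](C)(C)C(C)(C)C
F0 | step 9 | none | none
A1 | alternative 1 | tetrakis(methoxymethyl) ether of the target | COCOc1c(OCOC)c(Br)c(COCc2c(Br)c(OCOC)c(OCOC)cc2Br)c(Br)c1Br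
A2 | alternative 1 | 2,5-dibromo-3,4-bis(methoxymethoxy)thiophene 1,1-dioxide | COCOC1=C(Br)S(=O)(=O)C(Br)=C1OCOC
A3 | alternative 1 | 3-bromoprop-2-yn-1-yl 2,6-dibromo-3,4-bis(methoxymethoxy)benzyl ether | BrC#CCOCc1c(Br)cc(OCOC)c(OCOC)c1Br
A4 | alternative 2 | 2,6-dibromo-3,4-bis(pinacolboryl)benzyl 2,5,6-tribromo-3,4-diacetoxybenzyl ether | CC(=O)Oc1c(OC(C)=O)c(Br)c(COCc2c(Br)c(B3OC(C)(C)C(C)(C)O3)c(B3OC(C)(C)C(C)(C)O3)cc2Br)c(Br)c1Br
A5 | alternative 2 | 3,5-dibromo-4-{[(2,5,6-tribromo-3,4-diacetoxybenzyl)oxy]methyl}-2H-pyran-2-one | O=C1OC=C(Br)C(COCc2c(Br)c(OC(C)=O)c(OC(C)=O)c(Br)c2Br)=C1Br
A6 | alternative 2 | bis(pinacolatoboryl)acetylene | CC1(C)OB(C#CB2OC(C)(C)C(C)(C)O2)OC1(C)C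
A7 | alternative 3 | tetrakis(tert-butyldimethylsilyl) ether of the target | CC(C)(C)[Si](C)(C)Oc1cc(Br)c(COCc2c(Br)c(O[Si](C)(C)C(C)(C)C)c(O[Si](C)(C)C(C)(C)C)c(Br)c2Br)c(Br)c1O[Si](C)(C)C(C)(C)C
A8 | alternative 3 | 3,5-dibromo-1,2-bis(tert-butyldimethylsilyloxy)benzene | CC(C)(C)[Si](C)(C)Oc1cc(Br)cc(Br)c1O[Si](C)(C)C(C)(C)C
A9 | alternative 3 | 3,4,6-tribromo-1,2-bis(tert-butyldimethylsilyloxy)benzene | CC(C)(C)[Si](C)(C)Oc1c(Br)cc(Br)c(Br)c1O[Si](C)(C)C(C)(C)C
A10 | alternative 3 | bis(chloromethyl) ether | ClCOCCl
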